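## Structural features

Compound 20 is a bicyclic diterpenoid with the halimane skeleton. Ring A (C1–C5, C10) and ring B (C5–C10) share the tetrasubstituted C5=C10 alkene, which sits between two quaternary carbons: C4 with two methyls and C9 with a methyl (C20) and the C11–C16 side chain. Ring B carries four contiguous stereocentres, C6 to C9. The free C6 hydroxyl and the C7 acetate are cis to each other and on the face of the C9 methyl; the C8 methyl (C17) is on the other face, trans to the C9 methyl and cis to the side chain. The fifth stereocentre, the tertiary allylic carbinol C13 (R), is two methylene groups from the ring and cannot be set by relay from it. Fragile groups are this tertiary allylic alcohol (ionisation and allylic transposition in acid), the allylic C6 hydroxyl, the acetate beside a free cis hydroxyl (migration in base) and the terminal vinyl group (competes in any alkene oxidation). The real difficulty is threefold: an unactivated tetrasubstituted alkene between two quaternary carbons, a quaternary C9 of defined configuration next to C8, and a cis-diol that must be placed on one face and then differentiated. The key step exploits the fact that C4 with C18 and C19, C5–C10 of ring B and C17, including the C8 configuration, are the ten carbons of (R)-pulegone 1. Ring A then lacks only C1–C3 and the C1–C10 bond, which is made at the former ring-B carbonyl carbon, so the alkene position follows from a triflate and not from an elimination.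

## Logic of the disconnections

20 to 19. The ester C–O bond at C7 is cut last, because an acetate would not survive the hydride, base and zinc steps of the side-chain work. This leaves the triol 19. The forward step must acylate O7 in the presence of O6 and the tertiary O13.

19 to 17 (through 18). The C14=C15 alkene and the C13 hydroxyl are traced back to a 2,3-epoxy sulfonate, so the C13–O bond is never broken and C13 can be set by a reagent. The vinyl group, which no alkene oxidation would tolerate, appears only after ring B is oxidised. The forward step needs a reductive opening that tolerates a free diol.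

17 to 16 to 15. First the sulfonate S–O bond at C15 is cut, then the C6–O and C7–O bonds. This returns the cis-diol to the C6=C7 alkene of a 5(10),6-diene and removes two stereocentres. The forward steps must hit C6=C7 and not C5=C10, on the face anti to the C8 methyl, and must sulfonylate only the primary hydroxyl.

15 to 14. The two epoxide C–O bonds are cut. C13 and C14 become an E-trisubstituted allylic alcohol, the best substrate class for titanium–tartrate epoxidation. The forward step needs geometrically pure alkene, because alkene geometry becomes C13 configuration.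

14 to 13 to 12. The C13=C14 bond is cut (olefination, then ester reduction), leaving a methyl ketone with only C11–C13 and C16 in the side chain. The forward step must favour the E isomer.

12 to 11. The C13 carbonyl is masked as its dioxolane, so that it survives enolate chemistry, hydroboration and the coupling.

11 to 9 (through 10). The C1–C10 bond is cut, opening ring A. The three-carbon unit C1–C3 becomes an allyl group on C4 and C10 becomes an enol triflate carbon. This gives a monocyclic ring B with all its carbons and both early stereocentres in place. The forward step must hydroborate the allyl group alone and close the ring before the alkylpalladium decays.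

9 to 8. The C10–O(S) bond is cut to give the C5=C6 enone. Because C9 is quaternary, only the C7 hydrogen can be removed, so the triflate can only form as the C10 triflate of the 5(10),6-diene.

8 to 7 to 4 and 6. The C9–C20 and C9–C11 bonds are cut in that order. The electrophile that enters second goes anti to the C8 methyl, so the side chain must go in first and the methyl last. An enone is chosen as the substrate because its kinetic enolate forms only at C9. 6 is cut back to the commercial bromide 5, which itself is too slow toward an enolate.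

4 to 3 to 1 and 2. The C5=C6 unsaturation is removed and the C3–C4 bond is cut. Conjugate allylation of 1 makes the quaternary C4 and, with silyl trapping, gives directly the enol ether needed for dehydrogenation. Doing this before the alkylations avoids a conjugate addition and an enol ether formation on a ketone flanked by a quaternary carbon.

## Other disconnections considered

Alternative 1: The cut runs through C7–C8 and C9–C10 and removes ring B as a cycloadduct. In the forward step, diene A2 (C10=C5–C6=C7) and the menthyloxy butenolide A3 (C8=C9) would combine thermally to the cis-fused lactone acetal A1.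
- In favour: two skeletal bonds, ring B, C8 and the quaternary C9 arise in one concerted step. The cis lactone fusion puts C17 and C11 on the same face, exactly the relation of the C8 methyl and the C9 side chain in 20. The menthyloxy group should send the diene to the opposite face of A3, so absolute configuration comes from a recoverable auxiliary.
- Against: A3 is a trisubstituted dienophile that must form a quaternary centre. The s-cis form of A2 is penalised by the gem-dimethyl group next to C5. The two alkyl substituents of A2 direct the orientation in opposite senses.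
- Distance from A1 to 20: the C11 carbonyl needs five more carbons, the acetal carbon C17 must become a methyl, the C5=C6 alkene must move to C5=C10, and the C6 and C7 oxygens must be introduced without a C6=C7 alkene.
- Comparison: for the C8/C9 pair the cycloaddition is the better solution (one step, relative configuration fixed by concertedness, no metal). The chosen plan is better after the key step, because the coupling leaves the alkene at C5=C10 and a C6=C7 alkene ready for the diol. Overall step economy favours the chosen plan.

Alternative 2: The cut is the C6–C7 bond, which opens ring B to the dialdehyde A5. In the forward step SmI2 would reduce the C6 enal and the C7 aldehyde, and the two ketyls would couple to the diol A4.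
- In favour: the C6–C7 bond, ring B and both carbinols come in one step, and chelation of both ketyl oxygens to samarium should make them cis. The closure is as late as possible, with the side chain and C13 complete. From A4 only desilylation and C7 acetylation remain, so the end of this route is shorter than that of the chosen plan and needs no alkene differentiation; this is its clear advantage.
- Against: A5 carries C8 and the quaternary C9 on an open chain attached to a tetrasubstituted enal, so these centres must be built without a ring to relay configuration. The conjugated aldehyde can be reduced or coupled through C10. Which face the cis-diol takes relative to the C8 methyl is not obvious.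
- Comparison: the chosen plan builds C8 and C9 on a ring, where facial bias is dependable, and closes ring A by a site-specific palladium coupling instead of a radical-anion coupling. Alternative 2 is shorter after its key step and judged longer before it, so no gain in total steps is expected.

Alternative 3: The cut is the C4–C5 bond. In the forward step acid would protonate the 4-methylpent-3-enyl chain of the monocyclic enone A7; the tertiary C4 cation would be captured by the enone α-carbon C5, and proton loss would give the bicyclic enone A6.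
- In favour: no metal and no leaving group are needed, and ring A with its gem-dimethyl carbon forms in one step. Like the chosen key step it makes one ring, one bond and no stereocentre. The C6 carbonyl of A6 distinguishes C6 from C7 from the start: C7 could be oxygenated through the enolate anti to the C8 methyl and acetylated before C6 is reduced. On this point it is better than the chosen plan, which needs a selective acetylation at the end. A7 should be reachable in about as many steps as 9.
- Against: the nucleophile is the electron-poor α-carbon of an enone. The cation can instead lose a proton, add water or meet the C13 carbonyl. The new bond joins a quaternary carbon to a fully substituted alkene carbon. Pulegone does not map onto A7, so C8 needs another source of absolute configuration. The C6 ketone must later be reduced to the β-alcohol and kept apart from the C13 ketone.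
- Comparison: step count is equal or slightly better if the cyclisation works, but the mechanism is less predictable than a cross-coupling whose regiochemistry is fixed by the triflate.

Key step: step 7

Assumption: atoms carry halimane numbers (rings C1–C10, side chain C11–C16, C17 on C8, C18 and C19 on C4, C20 on C9); in these terms 20 is 6S,7R,8S,9R,13R, that is 6β-OH, 7β-OAc, 8α-CH3, 9β-CH3, and C8 of 1 already has this configuration.

## Route

Step 1
Reactants: 1 (R)-(+)-pulegone; 2 allylmagnesium bromide
Product: 3 trimethyl{[(5R)-5-methyl-2-(2-methylpent-4-en-2-yl)cyclohex-1-en-1-yl]oxy}silane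
Conditions: CuBr·SMe2 (1.1 equiv), 2 (1.1 equiv), THF, −78 °C; then 1, Me3SiCl (2 equiv), −78 → −40 °C; Et3N, pentane, cold aq. NaHCO3
Reagents that add atoms: chlorotrimethylsilane, C[Si](C)(C)Cl
Why: Copper-mediated conjugate addition (allylcopper from the Grignard reagent, accelerated by Me3SiCl) to the s-cis enone makes the quaternary C4 and the C3–C4 bond, and silylation traps the enolate regiospecifically as the C5=C10 silyl enol ether; no stereocentre is formed and C8 is untouched.

Step 2
Reactants: 3 trimethyl{[(5R)-5-methyl-2-(2-methylpent-4-en-2-yl)cyclohex-1-en-1-yl]oxy}silane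
Product: 4 (5R)-5-methyl-2-(2-methylpent-4-en-2-yl)cyclohex-2-en-1-one
Conditions: Pd(OAc)2 (1.0 equiv), MeCN, 25 °C
Reagents that add atoms: none
Why: Saegusa–Ito oxidation: divalent palladium replaces silicon to give the C5-bound palladium enolate, and syn β-hydride elimination can only take a hydrogen from C6 because C4 is quaternary, so only the C5=C6 enone is expected; the allyl alkene is too close to insert into the C5–Pd bond.

Step 3
Reactants: 5 2-(2-bromoethyl)-2-methyl-1,3-dioxolane
Product: 6 2-(2-iodoethyl)-2-methyl-1,3-dioxolane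
Conditions: NaI (2 equiv), NaHCO3 (cat.), acetone, reflux
Reagents that add atoms: sodium iodide, [Na+].[I-]
Why: Finkelstein halide exchange (SN2), driven by precipitation of NaBr; the iodide is needed because the bromide is too sluggish toward a ketone enolate.

Step 4
Reactants: 4 (5R)-5-methyl-2-(2-methylpent-4-en-2-yl)cyclohex-2-en-1-one; 6 2-(2-iodoethyl)-2-methyl-1,3-dioxolane
Product: 7 (5R)-5-methyl-6-[2-(2-methyl-1,3-dioxolan-2-yl)ethyl]-2-(2-methylpent-4-en-2-yl)cyclohex-2-en-1-one (both epimers at ring C6, which is C9 of the skeleton)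
Conditions: LiN(i-Pr)2, THF, −78 °C; then 6, DMPU, −78 → −20 °C
Reagents that add atoms: none
Why: A lithium amide deprotonates a cyclohexenone kinetically at the α′ carbon (C9), and the cross-conjugated enolate is alkylated there by SN2 displacement of the primary iodide; C9 forms as an epimer mixture, which does not matter because C9 becomes planar again in step 5.

Step 5
Reactants: 7 (5R)-5-methyl-6-[2-(2-methyl-1,3-dioxolan-2-yl)ethyl]-2-(2-methylpent-4-en-2-yl)cyclohex-2-en-1-one
Product: 8 (5R,6R)-5,6-dimethyl-6-[2-(2-methyl-1,3-dioxolan-2-yl)ethyl]-2-(2-methylpent-4-en-2-yl)cyclohex-2-en-1-one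
Conditions: LiN(i-Pr)2, THF, −78 → −40 °C; MeI, DMPU, −78 → 0 °C
Reagents that add atoms: iodomethane, CI
Why: Enolate alkylation: in the tetrasubstituted C9=C10 enolate the C8 methyl stands pseudoaxial to avoid A(1,2) strain with the C9 side chain, so iodomethane approaches the opposite face and the quaternary C9 gets its methyl trans to the C8 methyl and the side chain cis to it; C8 cannot epimerise.

Step 6
Reactants: 8 (5R,6R)-5,6-dimethyl-6-[2-(2-methyl-1,3-dioxolan-2-yl)ethyl]-2-(2-methylpent-4-en-2-yl)cyclohex-2-en-1-one
Product: 9 (5R,6R)-5,6-dimethyl-6-[2-(2-methyl-1,3-dioxolan-2-yl)ethyl]-2-(2-methylpent-4-en-2-yl)cyclohexa-1,3-dien-1-yl trifluoromethanesulfonate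
Conditions: KN(SiMe3)2, THF, −78 °C; PhNTf2, −78 → 0 °C
Reagents that add atoms: N-phenylbis(trifluoromethanesulfonimide), O=S(=O)(N(c1ccccc1)S(=O)(=O)C(F)(F)F)C(F)(F)F
Why: With C9 quaternary the enone has no α′ hydrogen, so the amide base removes a γ hydrogen from C7 and the linear dienolate is sulfonylated on oxygen (enol triflate formation), giving the C10 triflate of the 5(10),6-diene unambiguously; the dioxolane, the allyl group and both stereocentres are inert.

Step 7
Reactants: 9 (5R,6R)-5,6-dimethyl-6-[2-(2-methyl-1,3-dioxolan-2-yl)ethyl]-2-(2-methylpent-4-en-2-yl)cyclohexa-1,3-dien-1-yl trifluoromethanesulfonate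
Product: 11 2-methyl-2-{2-[(1R,2R)-1,2,5,5-tetramethyl-1,2,5,6,7,8-hexahydronaphthalen-1-yl]ethyl}-1,3-dioxolane, via alkylborane 10 (not isolated)
Conditions: 9-BBN-H (1.2 equiv), THF, 0 → 25 °C; then PdCl2(dppf) (10 mol %), AsPh3 (10 mol %), Cs2CO3 (3 equiv), DMF/THF/H2O, 50 °C, high dilution
Reagents that add atoms: 9-borabicyclo[3.3.1]nonane, B1C2CCCC1CCC2 (its boron bicycle is carried by 10 and leaves in the coupling; only hydrogen stays in 11)
Why: 9-BBN-H adds to the monosubstituted allyl alkene with boron on the terminal carbon C1, giving 10; the cis-disubstituted C6=C7 alkene and the hindered enol triflate alkene react far more slowly with this bulky borane, and the ketal is inert. Zerovalent palladium, formed from PdCl2(dppf), inserts into the C10–O bond of the dienyl triflate, the base turns the borane into a borate that hands the primary C1 alkyl group to palladium, and reductive elimination makes the C1–C10 bond. The closest known reaction type is the intramolecular B-alkyl Suzuki–Miyaura coupling of an alkenyl triflate with an alkylborane made in the same flask by 9-BBN hydroboration. Ring A closes as a six-membered ring through a seven-membered palladacycle; both carbons of the C5=C10 alkene end up in the new ring, so the closure is of the 6-endo kind at an sp2 carbon, which a cross-coupling allows because the tether is cis to the triflate by construction. No stereocentre is formed and none is at risk, since C9 is quaternary and the C8 hydrogen is not acidic under carbonate base. The selectivity needed is ring closure ahead of β-hydride elimination, protodeboronation and hydrolysis of the triflate; the bidentate wide-bite-angle ligand speeds reductive elimination, the gem-dimethyl group at C4 holds the chain near C10, and no other ring size is within reach. The alkene position was secured earlier, because the triflate can sit only on C10 when C9 has no hydrogen.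

Step 8
Reactants: 11 2-methyl-2-{2-[(1R,2R)-1,2,5,5-tetramethyl-1,2,5,6,7,8-hexahydronaphthalen-1-yl]ethyl}-1,3-dioxolane
Product: 12 4-[(1R,2R)-1,2,5,5-tetramethyl-1,2,5,6,7,8-hexahydronaphthalen-1-yl]butan-2-one
Conditions: pyridinium 4-toluenesulfonate (cat.), acetone/H2O, 50 °C
Reagents that add atoms: water, O
Why: Acid-catalysed acetal hydrolysis under buffered conditions frees the C13 methyl ketone; the acid is too weak to protonate the diene at a useful rate, and no stereocentre is involved.

Step 9
Reactants: 12 4-[(1R,2R)-1,2,5,5-tetramethyl-1,2,5,6,7,8-hexahydronaphthalen-1-yl]butan-2-one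
Product: 13 ethyl (2E)-3-methyl-5-[(1R,2R)-1,2,5,5-tetramethyl-1,2,5,6,7,8-hexahydronaphthalen-1-yl]pent-2-enoate
Conditions: (EtO)2P(O)CH2CO2Et, NaH, THF, 0 → 60 °C; chromatography to remove the 2Z isomer
Reagents that add atoms: triethyl phosphonoacetate, CCOC(=O)CP(=O)(OCC)OCC
Why: Horner–Wadsworth–Emmons olefination of the methyl ketone should favour the 2E enoate (ester trans to the larger C12 chain); the minor 2Z isomer must be removed here or after step 10, because alkene geometry becomes C13 configuration in step 11.

Step 10
Reactants: 13 ethyl (2E)-3-methyl-5-[(1R,2R)-1,2,5,5-tetramethyl-1,2,5,6,7,8-hexahydronaphthalen-1-yl]pent-2-enoate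
Product: 14 (2E)-3-methyl-5-[(1R,2R)-1,2,5,5-tetramethyl-1,2,5,6,7,8-hexahydronaphthalen-1-yl]pent-2-en-1-ol
Conditions: i-Bu2AlH (2.5 equiv), CH2Cl2, −78 °C; aq. potassium sodium tartrate
Reagents that add atoms: none
Why: 1,2-Reduction of the conjugated ester by the aluminium hydride at low temperature gives the allylic alcohol without touching the diene or the alkene geometry.

Step 11
Reactants: 14 (2E)-3-methyl-5-[(1R,2R)-1,2,5,5-tetramethyl-1,2,5,6,7,8-hexahydronaphthalen-1-yl]pent-2-en-1-ol
Product: 15 [(2R,3R)-3-methyl-3-{2-[(1R,2R)-1,2,5,5-tetramethyl-1,2,5,6,7,8-hexahydronaphthalen-1-yl]ethyl}oxiran-2-yl]methanol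
Conditions: Ti(OiPr)4 (10 mol %), D-(−)-diethyl tartrate (12 mol %), t-BuOOH, 4 Å molecular sieves, CH2Cl2, −20 °C
Reagents that add atoms: tert-butyl hydroperoxide, CC(C)(C)OO
Why: Sharpless asymmetric epoxidation: the titanium tartrate complex binds the allylic hydroxyl and delivers the peroxide oxygen to one face, D-(−)-tartrate giving the (2R,3R)-epoxide of an E-3,3-disubstituted allylic alcohol under reagent control, so C13 becomes R independently of the remote ring stereocentres; the diene has no hydroxyl handle and is not epoxidised by this system.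

Step 12
Reactants: 15 [(2R,3R)-3-methyl-3-{2-[(1R,2R)-1,2,5,5-tetramethyl-1,2,5,6,7,8-hexahydronaphthalen-1-yl]ethyl}oxiran-2-yl]methanol
Product: 16 (1S,2R,3S,4R)-4-{2-[(2R,3R)-3-(hydroxymethyl)-2-methyloxiran-2-yl]ethyl}-3,4,8,8-tetramethyl-1,2,3,4,5,6,7,8-octahydronaphthalene-1,2-diol
Conditions: OsO4 (2 mol %), N-methylmorpholine N-oxide, acetone/H2O, 0 → 25 °C; aq. Na2SO3
Reagents that add atoms: N-methylmorpholine N-oxide, C[N+]1([O-])CCOCC1; water, O (both oxygens pass through catalytic osmium tetroxide, O=[Os](=O)(=O)=O)
Why: Catalytic osmium tetroxide dihydroxylation attacks the cis-disubstituted C6=C7 alkene and not the tetrasubstituted C5=C10 alkene shielded by two quaternary carbons; the suprafacial [3+2] addition should occur on the face opposite to the allylic C8 methyl, giving the 6β,7β-diol (6S,7R); the epoxy alcohol is stable to these neutral conditions.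

Step 13
Reactants: 16 (1S,2R,3S,4R)-4-{2-[(2R,3R)-3-(hydroxymethyl)-2-methyloxiran-2-yl]ethyl}-3,4,8,8-tetramethyl-1,2,3,4,5,6,7,8-octahydronaphthalene-1,2-diol
Product: 17 [(2R,3R)-3-{2-[(1R,2S,3R,4S)-3,4-dihydroxy-1,2,5,5-tetramethyl-1,2,3,4,5,6,7,8-octahydronaphthalen-1-yl]ethyl}-3-methyloxiran-2-yl]methyl 4-methylbenzenesulfonate
Conditions: TsCl (1.1 equiv), pyridine, CH2Cl2, 0 °C
Reagents that add atoms: 4-toluenesulfonyl chloride, Cc1ccc(cc1)S(=O)(=O)Cl
Why: Sulfonylation in pyridine is selective for the unhindered primary hydroxyl over the secondary C7 hydroxyl and the C6 hydroxyl, which is allylic and crowded by the C4 gem-dimethyl group.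

Step 14
Reactants: 17 [(2R,3R)-3-{2-[(1R,2S,3R,4S)-3,4-dihydroxy-1,2,5,5-tetramethyl-1,2,3,4,5,6,7,8-octahydronaphthalen-1-yl]ethyl}-3-methyloxiran-2-yl]methyl 4-methylbenzenesulfonate
Product: 19 (1S,2R,3S,4R)-4-[(3R)-3-hydroxy-3-methylpent-4-en-1-yl]-3,4,8,8-tetramethyl-1,2,3,4,5,6,7,8-octahydronaphthalene-1,2-diol, via epoxy iodide 18 (not isolated)
Conditions: NaI, Zn dust, butan-2-one, 80 °C
Reagents that add atoms: sodium iodide, [Na+].[I-] (iodine is carried only by 18)
Why: Finkelstein exchange gives the epoxy iodide, zinc inserts into the C–I bond and β-elimination opens the epoxide (reductive opening of a 2,3-epoxy halide), forming the C14=C15 vinyl group while the C13–O bond and so the R configuration stay untouched; free hydroxyls are tolerated.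

Step 15
Reactants: 19 (1S,2R,3S,4R)-4-[(3R)-3-hydroxy-3-methylpent-4-en-1-yl]-3,4,8,8-tetramethyl-1,2,3,4,5,6,7,8-octahydronaphthalene-1,2-diol
Product: 20 (1S,2R,3S,4R)-1-hydroxy-4-[(3R)-3-hydroxy-3-methylpent-4-en-1-yl]-3,4,8,8-tetramethyl-1,2,3,4,5,6,7,8-octahydronaphthalen-2-yl acetate (CNP0126002.3)
Conditions: Ac2O (1.1 equiv), pyridine, CH2Cl2, 0 °C
Reagents that add atoms: acetic anhydride, CC(=O)OC(C)=O
Why: Acylation under mild base should distinguish the equatorial C7 hydroxyl from the C6 hydroxyl, which is pseudoaxial and crowded by the C4 gem-dimethyl group, and from the tertiary C13 hydroxyl, which does not acylate without forcing; one equivalent of anhydride at 0 °C limits over-acylation and migration.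

## Compound list

1 | (R)-(+)-pulegone, (5R)-5-methyl-2-(propan-2-ylidene)cyclohexan-1-one | C[C@@H]1CCC(=C(C)C)C(=O)C1 | starting material
2 | allylmagnesium bromide | C=CC[Mg]Br | starting material
3 | trimethyl{[(5R)-5-methyl-2-(2-methylpent-4-en-2-yl)cyclohex-1-en-1-yl]oxy}silane | C[C@@H]1CCC(C(C)(C)CC=C)=C(O[Si](C)(C)C)C1 | intermediate
4 | (5R)-5-methyl-2-(2-methylpent-4-en-2-yl)cyclohex-2-en-1-one | C[C@@H]1CC=C(C(C)(C)CC=C)C(=O)C1 | intermediate
5 | 2-(2-bromoethyl)-2-methyl-1,3-dioxolane | CC1(CCBr)OCCO1 | starting material
6 | 2-(2-iodoethyl)-2-methyl-1,3-dioxolane | CC1(CCI)OCCO1 | intermediate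
7 | (5R)-5-methyl-6-[2-(2-methyl-1,3-dioxolan-2-yl)ethyl]-2-(2-methylpent-4-en-2-yl)cyclohex-2-en-1-one (both C6 epimers, C6 left undefined) | C[C@@H]1CC=C(C(C)(C)CC=C)C(=O)C1CCC2(C)OCCO2 | intermediate
8 | (5R,6R)-5,6-dimethyl-6-[2-(2-methyl-1,3-dioxolan-2-yl)ethyl]-2-(2-methylpent-4-en-2-yl)cyclohex-2-en-1-one | CC1(CC[C@@]2(C)C(=O)C(C(C)(C)CC=C)=CC[C@H]2C)OCCO1 | intermediate
9 | (5R,6R)-5,6-dimethyl-6-[2-(2-methyl-1,3-dioxolan-2-yl)ethyl]-2-(2-methylpent-4-en-2-yl)cyclohexa-1,3-dien-1-yl trifluoromethanesulfonate | CC1(CC[C@@]2(C)C(OS(=O)(=O)C(F)(F)F)=C(C=C[C@H]2C)C(C)(C)CC=C)OCCO1 | intermediate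
10 | (5R,6R)-2-[5-(9-borabicyclo[3.3.1]nonan-9-yl)-2-methylpentan-2-yl]-5,6-dimethyl-6-[2-(2-methyl-1,3-dioxolan-2-yl)ethyl]cyclohexa-1,3-dien-1-yl trifluoromethanesulfonate (formed in the flask, not isolated) | CC1(CC[C@@]2(C)C(OS(=O)(=O)C(F)(F)F)=C(C=C[C@H]2C)C(C)(C)CCCB3C4CCCC3CCC4)OCCO1 | intermediate
11 | 2-methyl-2-{2-[(1R,2R)-1,2,5,5-tetramethyl-1,2,5,6,7,8-hexahydronaphthalen-1-yl]ethyl}-1,3-dioxolane | CC1(CC[C@@]2(C)C3=C(C=C[C@H]2C)C(C)(C)CCC3)OCCO1 | intermediate
12 | 4-[(1R,2R)-1,2,5,5-tetramethyl-1,2,5,6,7,8-hexahydronaphthalen-1-yl]butan-2-one | CC(=O)CC[C@@]1(C)C2=C(C=C[C@H]1C)C(C)(C)CCC2 | intermediate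
13 | ethyl (2E)-3-methyl-5-[(1R,2R)-1,2,5,5-tetramethyl-1,2,5,6,7,8-hexahydronaphthalen-1-yl]pent-2-enoate | CCOC(=O)/C=C(\C)CC[C@@]1(C)C2=C(C=C[C@H]1C)C(C)(C)CCC2 | intermediate
14 | (2E)-3-methyl-5-[(1R,2R)-1,2,5,5-tetramethyl-1,2,5,6,7,8-hexahydronaphthalen-1-yl]pent-2-en-1-ol | OC/C=C(\C)CC[C@@]1(C)C2=C(C=C[C@H]1C)C(C)(C)CCC2 | intermediate
15 | [(2R,3R)-3-methyl-3-{2-[(1R,2R)-1,2,5,5-tetramethyl-1,2,5,6,7,8-hexahydronaphthalen-1-yl]ethyl}oxiran-2-yl]methanol | OC[C@H]1O[C@]1(C)CC[C@@]2(C)C3=C(C=C[C@H]2C)C(C)(C)CCC3 | intermediate
16 | (1S,2R,3S,4R)-4-{2-[(2R,3R)-3-(hydroxymethyl)-2-methyloxiran-2-yl]ethyl}-3,4,8,8-tetramethyl-1,2,3,4,5,6,7,8-octahydronaphthalene-1,2-diol | OC[C@H]1O[C@]1(C)CC[C@@]2(C)C3=C([C@H](O)[C@H](O)[C@H]2C)C(C)(C)CCC3 | intermediate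
17 | [(2R,3R)-3-{2-[(1R,2S,3R,4S)-3,4-dihydroxy-1,2,5,5-tetramethyl-1,2,3,4,5,6,7,8-octahydronaphthalen-1-yl]ethyl}-3-methyloxiran-2-yl]methyl 4-methylbenzenesulfonate | Cc1ccc(cc1)S(=O)(=O)OC[C@H]1O[C@]1(C)CC[C@@]2(C)C3=C([C@H](O)[C@H](O)[C@H]2C)C(C)(C)CCC3 | intermediate
18 | (1S,2R,3S,4R)-4-{2-[(2R,3S)-3-(iodomethyl)-2-methyloxiran-2-yl]ethyl}-3,4,8,8-tetramethyl-1,2,3,4,5,6,7,8-octahydronaphthalene-1,2-diol (formed in the flask, not isolated) | IC[C@H]1O[C@]1(C)CC[C@@]2(C)C3=C([C@H](O)[C@H](O)[C@H]2C)C(C)(C)CCC3 | intermediate
19 | (1S,2R,3S,4R)-4-[(3R)-3-hydroxy-3-methylpent-4-en-1-yl]-3,4,8,8-tetramethyl-1,2,3,4,5,6,7,8-octahydronaphthalene-1,2-diol | C=C[C@](C)(O)CC[C@@]1(C)C2=C([C@H](O)[C@H](O)[C@H]1C)C(C)(C)CCC2 | intermediate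
20 | (1S,2R,3S,4R)-1-hydroxy-4-[(3R)-3-hydroxy-3-methylpent-4-en-1-yl]-3,4,8,8-tetramethyl-1,2,3,4,5,6,7,8-octahydronaphthalen-2-yl acetate (CNP0126002.3) | C=C[C@](C)(O)CC[C@@]1(C)C2=C([C@H](O)[C@H](OC(C)=O)[C@H]1C)C(C)(C)CCC2 | target

## Step count and least certain steps

Total step count: 15. Longest linear sequence: 14 steps (1 to 20 through steps 1, 2 and 4–15); step 3 is a one-step branch that supplies 6.

Step 7 (key step). What may go wrong: slow transmetalation at the crowded C10–Pd centre, which is flanked by the quaternary C9 and the tert-alkyl group on C5. This leaves time for protodeboronation, for hydrolysis of the triflate by aqueous base, or for reduction of the triflate after β-hydride elimination. Over-hydroboration at C6=C7 is possible if borane is in excess. Fallback: the same C1–C10 bond by intramolecular Negishi coupling, which needs no aqueous base. From 9, hydroboration with 9-BBN-H and oxidation with NaBO3·4H2O would give the primary alcohol F1. I2/PPh3/imidazole would give the primary iodide F2. Zinc insertion (Zn dust, LiCl, THF) would give the alkylzinc iodide F3, which is not isolated and is cyclised with Pd(OAc)2 and 2-dicyclohexylphosphino-2′,6′-dimethoxybiphenyl. The fallback returns to the route at 11.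

Step 4. What may go wrong: slow SN2 displacement at the β-branched, ketal-bearing primary iodide, so that proton transfer between enolate and product (dialkylation, recovered 4) and E2 loss of HI from 6 compete. Fallback: make the C9–C11 bond by conjugate addition instead of displacement. From 4, LiN(i-Pr)2/Me3SiCl would give the 2-silyloxydiene F4. Mukaiyama–Michael addition to methyl vinyl ketone (TiCl4, CH2Cl2, −78 °C) would give the 1,5-diketone F5. Ethylene glycol with pyridinium 4-toluenesulfonate (benzene, reflux) should ketalise only the unconjugated methyl ketone. The fallback returns to the route at 7.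

Step 5. What may go wrong: deprotonation at C7 (γ) in competition with the hindered tertiary C9 hydrogen, followed by proton shuffling or O-methylation, and incomplete facial control. Fallback: move both alkylations to the saturated series, where C7 is not acidic. From 3, methanolysis (K2CO3, MeOH) would give the saturated ketone F6. LiN(i-Pr)2 and 6 would give the C9-alkylated ketone F7; the other α-hydrogen, on C5, is shielded by the tert-alkyl group. LiN(i-Pr)2 and MeI would give the ketone F8 with quaternary C9, the methyl again entering anti to the C8 methyl. F8 has a single α-hydrogen, so Me3SiOTf/Et3N can only give the C5=C10 silyl enol ether F9, and Saegusa–Ito oxidation with Pd(OAc)2 returns to the route at 8.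

Step 9. What may go wrong: incomplete E selectivity in the olefination of a methyl ketone and incomplete removal of the Z isomer, which step 11 would turn into the C13 epimer. Fallback: set C13 directly at the ketone, with no alkene geometry involved. From 12, catalytic asymmetric Corey–Chaykovsky epoxidation would give the 2,2-disubstituted epoxide F10 (Me3S(O)I/NaH, LaLi3(binaphthoxide)3 with a triarylphosphine oxide, using the catalyst antipode that gives R). OsO4/N-methylmorpholine N-oxide as in step 12 would give the epoxy diol F11. Excess dimethylsulfonium methylide (Me3SI, n-BuLi, THF) opens the epoxide at its CH2 terminus and eliminates Me2S to the vinyl carbinol. The fallback returns to the route at 19.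

Step 12. What may go wrong: insufficient or reversed facial selectivity of the osmylation, because the β face, though free of the allylic C8 methyl, carries the C9 methyl two carbons from C7. Fallback (for attack preferring the α face): Woodward cis-hydroxylation, in which iodine takes the accessible face and the neighbouring acetate then delivers both oxygens to the opposite face. Wet acetic acid and silver ion would open an epoxide, so it is done before step 11. From 13, I2/AgOAc in AcOH, then aqueous AcOH, would give the 6β,7β-diol monoacetate F12. K2CO3/EtOH would give the diol F13, and Et3SiOTf/2,6-lutidine the bis(triethylsilyl) ether F14. i-Bu2AlH would give the allylic alcohol F15, and the epoxidation of step 11 the epoxy alcohol F16. Bu4NF removes both silyl groups and returns to the route at 16.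

Step 15. What may go wrong: loss of regiocontrol in the acylation (C6 ester or diester) or acetyl migration from O7 to O6 during work-up. Fallback: activation through tin. From 19, Bu2SnO (toluene, reflux, removal of water) would give the 6,7-O-dibutylstannylene acetal F17, whose equatorial oxygen (O7) is the more nucleophilic. AcCl at 0 °C then acylates O7 and returns to the route at 20.

## Further compounds

F1 | step 7 | (5R,6R)-2-(5-hydroxy-2-methylpentan-2-yl)-5,6-dimethyl-6-[2-(2-methyl-1,3-dioxolan-2-yl)ethyl]cyclohexa-1,3-dien-1-yl trifluoromethanesulfonate | CC1(CC[C@@]2(C)C(OS(=O)(=O)C(F)(F)F)=C(C=C[C@H]2C)C(C)(C)CCCO)OCCO1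
F2 | step 7 | (5R,6R)-2-(5-iodo-2-methylpentan-2-yl)-5,6-dimethyl-6-[2-(2-methyl-1,3-dioxolan-2-yl)ethyl]cyclohexa-1,3-dien-1-yl trifluoromethanesulfonate | CC1(CC[C@@]2(C)C(OS(=O)(=O)C(F)(F)F)=C(C=C[C@H]2C)C(C)(C)CCCI)OCCO1
F3 | step 7 | alkylzinc iodide from F2 (zinc on C1, not isolated) | CC1(CC[C@@]2(C)C(OS(=O)(=O)C(F)(F)F)=C(C=C[C@H]2C)C(C)(C)CCC[Zn]I)OCCO1
F4 | step 4 | trimethyl{[(6R)-6-methyl-3-(2-methylpent-4-en-2-yl)cyclohexa-1,3-dien-2-yl]oxy}silane | C[C@@H]1CC=C(C(C)(C)CC=C)C(O[Si](C)(C)C)=C1
F5 | step 4 | (5R)-5-methyl-2-(2-methylpent-4-en-2-yl)-6-(3-oxobutyl)cyclohex-2-en-1-one (C6 epimers) | C[C@@H]1CC=C(C(C)(C)CC=C)C(=O)C1CCC(C)=O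
F6 | step 5 | (5R)-5-methyl-2-(2-methylpent-4-en-2-yl)cyclohexan-1-one (C2 epimers) | C[C@@H]1CCC(C(C)(C)CC=C)C(=O)C1
F7 | step 5 | (3R)-3-methyl-2-[2-(2-methyl-1,3-dioxolan-2-yl)ethyl]-6-(2-methylpent-4-en-2-yl)cyclohexan-1-one (epimers at C2 and C6) | C[C@@H]1CCC(C(C)(C)CC=C)C(=O)C1CCC2(C)OCCO2
F8 | step 5 | (2R,3R)-2,3-dimethyl-2-[2-(2-methyl-1,3-dioxolan-2-yl)ethyl]-6-(2-methylpent-4-en-2-yl)cyclohexan-1-one (C6 epimers) | CC1(CC[C@@]2(C)C(=O)C(C(C)(C)CC=C)CC[C@H]2C)OCCO1
F9 | step 5 | trimethyl{[(5R,6R)-5,6-dimethyl-6-[2-(2-methyl-1,3-dioxolan-2-yl)ethyl]-2-(2-methylpent-4-en-2-yl)cyclohex-1-en-1-yl]oxy}silane | CC1(CC[C@@]2(C)C(O[Si](C)(C)C)=C(C(C)(C)CC=C)CC[C@H]2C)OCCO1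
F10 | step 9 | (2R)-2-methyl-2-{2-[(1R,2R)-1,2,5,5-tetramethyl-1,2,5,6,7,8-hexahydronaphthalen-1-yl]ethyl}oxirane | C[C@]1(CO1)CC[C@@]2(C)C3=C(C=C[C@H]2C)C(C)(C)CCC3
F11 | step 9 | (1S,2R,3S,4R)-3,4,8,8-tetramethyl-4-{2-[(2R)-2-methyloxiran-2-yl]ethyl}-1,2,3,4,5,6,7,8-octahydronaphthalene-1,2-diol | C[C@]1(CO1)CC[C@@]2(C)C3=C([C@H](O)[C@H](O)[C@H]2C)C(C)(C)CCC3
F12 | step 12 | ethyl (2E)-5-[(1R,2S,3R,4S)-4-acetoxy-3-hydroxy-1,2,5,5-tetramethyl-1,2,3,4,5,6,7,8-octahydronaphthalen-1-yl]-3-methylpent-2-enoate (drawn as the O6 acetate; the O7 isomer would serve equally) | CCOC(=O)/C=C(\C)CC[C@@]1(C)C2=C([C@H](OC(C)=O)[C@H](O)[C@H]1C)C(C)(C)CCC2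
F13 | step 12 | ethyl (2E)-5-[(1R,2S,3R,4S)-3,4-dihydroxy-1,2,5,5-tetramethyl-1,2,3,4,5,6,7,8-octahydronaphthalen-1-yl]-3-methylpent-2-enoate | CCOC(=O)/C=C(\C)CC[C@@]1(C)C2=C([C@H](O)[C@H](O)[C@H]1C)C(C)(C)CCC2
F14 | step 12 | ethyl (2E)-3-methyl-5-[(1R,2S,3R,4S)-1,2,5,5-tetramethyl-3,4-bis(triethylsilyloxy)-1,2,3,4,5,6,7,8-octahydronaphthalen-1-yl]pent-2-enoate | CCOC(=O)/C=C(\C)CC[C@@]1(C)C2=C([C@H](O[Si](CC)(CC)CC)[C@H](O[Si](CC)(CC)CC)[C@H]1C)C(C)(C)CCC2
F15 | step 12 | (2E)-3-methyl-5-[(1R,2S,3R,4S)-1,2,5,5-tetramethyl-3,4-bis(triethylsilyloxy)-1,2,3,4,5,6,7,8-octahydronaphthalen-1-yl]pent-2-en-1-ol | OC/C=C(\C)CC[C@@]1(C)C2=C([C@H](O[Si](CC)(CC)CC)[C@H](O[Si](CC)(CC)CC)[C@H]1C)C(C)(C)CCC2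
F16 | step 12 | [(2R,3R)-3-methyl-3-{2-[(1R,2S,3R,4S)-1,2,5,5-tetramethyl-3,4-bis(triethylsilyloxy)-1,2,3,4,5,6,7,8-octahydronaphthalen-1-yl]ethyl}oxiran-2-yl]methanol | OC[C@H]1O[C@]1(C)CC[C@@]2(C)C3=C([C@H](O[Si](CC)(CC)CC)[C@H](O[Si](CC)(CC)CC)[C@H]2C)C(C)(C)CCC3
F17 | step 15 | 6,7-O-dibutylstannylene acetal of 19 (2,2-dibutyl-1,3,2-dioxastannolane fused at C6 and C7) | C=C[C@](C)(O)CC[C@@]1(C)C2=C([C@@H]3O[Sn](CCCC)(CCCC)O[C@@H]3[C@H]1C)C(C)(C)CCC2
A1 | alternative 1 | cis-fused Diels–Alder lactone menthyl acetal with the alkene at C5=C6 | O=C1O[C@@H](O[C@@H]4C[C@H](C)CC[C@H]4C(C)C)[C@@H]2CC=C3[C@@H]([C@]12C)CCCC3(C)C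
A2 | alternative 1 | 1-ethenyl-6,6-dimethylcyclohex-1-ene | C=CC1=CCCCC1(C)C
A3 | alternative 1 | (5R)-3-methyl-5-{[(1R,2S,5R)-5-methyl-2-(propan-2-yl)cyclohexyl]oxy}furan-2(5H)-one | O=C1O[C@@H](O[C@@H]2C[C@H](C)CC[C@H]2C(C)C)C=C1C
A4 | alternative 2 | 6β,7β-diol of the halima-5(10),14-diene with the C13 triethylsilyl ether | C=C[C@](C)(O[Si](CC)(CC)CC)CC[C@@]1(C)C2=C([C@H](O)[C@H](O)[C@H]1C)C(C)(C)CCC2
A5 | alternative 2 | seco ring B dialdehyde (C6 enal on C5, C7 aldehyde on C8) with the C13 triethylsilyl ether | C=C[C@](C)(O[Si](CC)(CC)CC)CC[C@](C)([C@H](C)C=O)C1=C(C=O)C(C)(C)CCC1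
A6 | alternative 3 | bicyclic 5(10)-en-6-one with the C13 methyl ketone | CC(=O)CC[C@@]1(C)C2=C(C(=O)C[C@H]1C)C(C)(C)CCC2
A7 | alternative 3 | (4R,5R)-4,5-dimethyl-3-(4-methylpent-3-en-1-yl)-4-(3-oxobutyl)cyclohex-2-en-1-one | CC(=O)CC[C@@]1(C)C(CCC=C(C)C)=CC(=O)C[C@H]1C
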